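**Plan**

- Oxane numbering used throughout: O1, C2 (2-arylethyl), C4 (ring A, the methoxy-dihydroxybenzene ring of the chalcone), C6 (4-hydroxyphenyl). The target is (2S,4R,6S), with all three ring substituents cis.
- Enabling feature: C4 carries only H besides ring A, and H4 is cis to H2 and H6. C4–C5 can therefore be taken back to a ring olefin C4=C5, which ring-closing metathesis cuts into a vinyl group on C6 and a 2-(ring A)allyl group on C2.
- Cuts in retrosynthetic order: the five MOM ethers; ring A–C(=O) (aryllithium plus cinnamoyl Weinreb amide); C4=C5 (metathesis, after removal of H2); O1–C6 (allylic etherification); ring A–C4 (Negishi coupling); C2–C3 (2-bromoallylation of a 3-arylpropanal).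
- Forward order: the C2–C3–C4 segment is built on the arylpropanal, ring A is attached, the O1–C6 ether is made, the oxane is closed as the only ring-forming event, then reduced, acylated on ring A and deprotected.
- Stereochemistry: C2 from reagent-controlled 2-bromoallylboration, C6 from catalyst-controlled iridium allylic etherification, C4 from hydrogenation anti to the two cis ring substituents. The E enone is carried in from methyl 4-hydroxycinnamate.

Key step: step 11

Remark: the sense of induction in steps 5 and 10 is assigned from the accepted chair and allyl-iridium models; both chiral reagents are available in either enantiomeric form.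

**Route**

Step 1
Reactants: 1 5-methoxyresorcinol
Product: 2 1-methoxy-3,5-bis(methoxymethoxy)benzene
Conditions: MOMCl (2.4 equiv), i-Pr2NEt, CH2Cl2, 0 °C → rt
Reagents that add atoms: chloromethyl methyl ether, COCCl
Why: Base-mediated O-alkylation of both phenols (Williamson-type acetal formation) should give the bis-MOM ether, whose two acetal oxygens later direct lithiation to the carbon between them.

Step 2
Reactants: 3 methyl 3-(4-hydroxyphenyl)propanoate
Product: 4 methyl 3-[4-(methoxymethoxy)phenyl]propanoate
Conditions: MOMCl, i-Pr2NEt, CH2Cl2, 0 °C → rt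
Reagents that add atoms: chloromethyl methyl ether, COCCl
Why: The same phenol O-alkylation installs a MOM ether that tolerates the hydride, organometallic, metathesis and hydrogenation steps and is removed with the others at the end.

Step 3
Reactants: 4 methyl 3-[4-(methoxymethoxy)phenyl]propanoate
Product: 5 3-[4-(methoxymethoxy)phenyl]propanal
Conditions: i-Bu2AlH (1.05 equiv), CH2Cl2, −78 °C; aq. potassium sodium tartrate
Reagents that add atoms: none
Why: Partial ester reduction with one equivalent of i-Bu2AlH at −78 °C should stop at the tetrahedral aluminium hemiacetal, which releases the aldehyde only on work-up.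

Step 4
Reactants: 6 2,3-dibromoprop-1-ene
Product: 7 tributyl(2-bromoprop-2-en-1-yl)stannane
Conditions: Bu3SnH, LiN(i-Pr)2, THF, 0 °C; then 6, −78 °C
Reagents that add atoms: tributyltin hydride (used as tributylstannyllithium made in the flask), CCCC[SnH](CCCC)CCCC
Why: SN2 displacement of the allylic bromide by the soft tributylstannyl anion (stannylation of an allylic halide) should leave the vinylic bromide untouched.

Step 5
Reactants: 5 3-[4-(methoxymethoxy)phenyl]propanal; 7 tributyl(2-bromoprop-2-en-1-yl)stannane
Product: 9 (3S)-5-bromo-1-[4-(methoxymethoxy)phenyl]hex-5-en-3-ol, via bromoallyl diazaborolidine 8 (not isolated)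
Conditions: (1R,2R)-TsNHCH(Ph)CH(Ph)NHTs, BBr3, CH2Cl2, 0 °C → rt, volatiles removed; 7, CH2Cl2, rt; then 5, −78 °C; pH 7 buffer
Reagents that add atoms: none
Why: Enantioselective 2-haloallylboration of an aldehyde by a chiral 1,3,2-diazaborolidine allylborane formed through tin-to-boron exchange; in the chair transition state with the aldehyde chain equatorial, the twofold-symmetric (R,R)-bis-sulfonamide is expected to direct the bromoallyl group to the re face, setting the (S) carbinol that becomes C2.

Step 6
Reactants: 9 (3S)-5-bromo-1-[4-(methoxymethoxy)phenyl]hex-5-en-3-ol; 2 1-methoxy-3,5-bis(methoxymethoxy)benzene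
Product: 12 (3S)-5-[4-methoxy-2,6-bis(methoxymethoxy)phenyl]-1-[4-(methoxymethoxy)phenyl]hex-5-en-3-ol, via ring A aryllithium 10 (not isolated), via ring A arylzinc chloride 11 (not isolated)
Conditions: 2 (2.5 equiv), n-BuLi, THF, 0 °C; ZnCl2, 0 °C → rt; then 9, Pd(OAc)2 (cat.), SPhos, THF, 60 °C
Reagents that add atoms: none
Why: Directed ortho-lithiation at the carbon flanked by both MOM ethers, transmetalation to zinc and Negishi cross-coupling with the 2-bromoalkene should join ring A to C4; the SPhos-ligated palladium catalyst accepts di-ortho-substituted arylzincs, the excess of 11 offsets the free hydroxyl, and the carbinol centre is not involved.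

Step 7
Reactants: 13 methyl (2E)-3-(4-hydroxyphenyl)prop-2-enoate
Product: 14 methyl (2E)-3-[4-(methoxymethoxy)phenyl]prop-2-enoate
Conditions: MOMCl, i-Pr2NEt, CH2Cl2, 0 °C → rt
Reagents that add atoms: chloromethyl methyl ether, COCCl
Why: Phenol O-alkylation as in step 1 gives one protected cinnamate that serves both the allylic carbonate (steps 8 and 9) and the Weinreb amide (step 13).

Step 8
Reactants: 14 methyl (2E)-3-[4-(methoxymethoxy)phenyl]prop-2-enoate
Product: 15 (2E)-3-[4-(methoxymethoxy)phenyl]prop-2-en-1-ol
Conditions: i-Bu2AlH (2.2 equiv), CH2Cl2, −78 → 0 °C; aq. potassium sodium tartrate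
Reagents that add atoms: none
Why: 1,2-Reduction of the enoate with excess i-Bu2AlH should give the allylic alcohol with the E double bond unchanged.

Step 9
Reactants: 15 (2E)-3-[4-(methoxymethoxy)phenyl]prop-2-en-1-ol
Product: 16 tert-butyl (2E)-3-[4-(methoxymethoxy)phenyl]prop-2-en-1-yl carbonate
Conditions: n-BuLi, THF, −78 °C; Boc2O, → rt
Reagents that add atoms: di-tert-butyl dicarbonate, CC(C)(C)OC(=O)OC(=O)OC(C)(C)C
Why: Acylation of the lithium alkoxide with Boc2O (carbonate formation) gives a leaving group that ionises readily on iridium and whose tert-butoxycarbonyl group is not transferred to an alkoxide nucleophile.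

Step 10
Reactants: 12 (3S)-5-[4-methoxy-2,6-bis(methoxymethoxy)phenyl]-1-[4-(methoxymethoxy)phenyl]hex-5-en-3-ol; 16 tert-butyl (2E)-3-[4-(methoxymethoxy)phenyl]prop-2-en-1-yl carbonate
Product: 19 (S,S)-bis-alkenyl ether carrying the 2-(ring A)allyl group on C2 and the vinyl group on C6, via lithium alkoxide 17 (not isolated), via copper alkoxide 18 (not isolated)
Conditions: 12, n-BuLi (1.0 equiv), THF, −78 → 0 °C; CuI, rt; then 16 (1.3 equiv), [Ir(cod)Cl]2 (2 mol %), (Sa,Sc,Sc)-phosphoramidite from (S)-BINOL and bis[(S)-1-phenylethyl]amine (4 mol %), THF, rt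
Reagents that add atoms: none
Why: Iridium-catalysed branched-selective asymmetric allylic etherification (Tsuji–Trost-type substitution through a cyclometalated iridium phosphoramidite allyl complex) with a soft monovalent copper alkoxide should attack the aryl-bearing allyl terminus; the (Sa,Sc,Sc) catalyst is expected to override the existing centre and set the new benzylic centre (S), which is the 2,6-cis series.

Step 11
Reactants: 19 (S,S)-bis-alkenyl ether
Product: 20 (2S,6S)-4-(ring A)-6-[4-(methoxymethoxy)phenyl]-2-{2-[4-(methoxymethoxy)phenyl]ethyl}-3,6-dihydro-2H-pyran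
Conditions: second-generation Hoveyda–Grubbs catalyst RuCl2(H2IMes)(=CH-C6H4-2-O-i-Pr) (10 mol %), 1,4-benzoquinone (20 mol %), toluene (5 mM), 80 °C, argon sparge
Reagents that add atoms: none
Why: Ring-closing olefin metathesis: the ruthenium benzylidene first exchanges with the unhindered vinyl group on C6, the resulting alkylidene adds intramolecularly to the 1,1-disubstituted alkene by [2+2] cycloaddition, and cycloreversion of the ruthenacyclobutane forms C4=C5 and a ruthenium methylidene while ethylene leaves the solution. The closest known reaction type is the metathesis closure of allyl homoallyl ethers to 3,6-dihydro-2H-pyrans, including trisubstituted ring olefins made from 1,1-disubstituted alkenes. The single ring formed, the six-membered oxacycle O1–C2–C3–C4=C5–C6, closes by metathesis between the two terminal alkenes, the only new bond being the endocyclic C4=C5. No stereocentre is created; C2 and C6 come from steps 5 and 10 and are not touched. The step needs ring closure to win over intermolecular metathesis and over ruthenium hydride migration of the allylic benzylic ether: high dilution and the inability of the gem-disubstituted alkene to homodimerise secure the first, 1,4-benzoquinone and removal of ethylene the second. Ring A, twisted out of the alkene plane by its two ortho MOM ethers, is bulky but electronically innocent, which is why the phosphine-free, thermally robust second-generation catalyst is used at 80 °C.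

Step 12
Reactants: 20 (2S,6S)-4-(ring A)-3,6-dihydro-2H-pyran
Product: 21 (2S,4R,6S)-4-[4-methoxy-2,6-bis(methoxymethoxy)phenyl]-2-[4-(methoxymethoxy)phenyl]-6-{2-[4-(methoxymethoxy)phenyl]ethyl}oxane
Conditions: H2 (1 atm), 10% Pd/C, EtOAc, rt
Reagents that add atoms: none
Why: Heterogeneous catalytic syn-hydrogenation of the trisubstituted ring olefin should occur from the face of the half-chair opposite the cis C2 and C6 substituents, so that H4 ends up cis to H2 and H6 (C4 = R, all-equatorial oxane); the neutral aprotic medium disfavours hydrogenolysis of the benzylic C6–O bond.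

Step 13
Reactants: 14 methyl (2E)-3-[4-(methoxymethoxy)phenyl]prop-2-enoate
Product: 22 (2E)-N-methoxy-3-[4-(methoxymethoxy)phenyl]-N-methylprop-2-enamide
Conditions: MeNH(OMe)·HCl, i-PrMgCl, THF, −20 → 0 °C
Reagents that add atoms: N,O-dimethylhydroxylamine hydrochloride, CNOC.Cl
Why: Aminolysis of the ester by the chloromagnesium amide of N,O-dimethylhydroxylamine (Weinreb amide formation from an ester) should be faster than conjugate addition at this temperature.

Step 14
Reactants: 21 (2S,4R,6S)-oxane; 22 (2E)-N-methoxy-3-[4-(methoxymethoxy)phenyl]-N-methylprop-2-enamide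
Product: 24 penta-MOM ether of the target chalcone, via lithiated oxane 23 (not isolated)
Conditions: n-BuLi, TMEDA, THF, −20 → 0 °C; then 22, −78 → 0 °C; aq. NH4Cl
Reagents that add atoms: none
Why: Directed ortho-metalation at the only ring A C–H, which lies between a MOM ether and the methoxy group and is therefore more acidic than the sites ortho to a single MOM ether on the other rings, followed by Weinreb ketone synthesis, in which the chelated tetrahedral adduct prevents over-addition and 1,2-addition gives the E chalcone.

Step 15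
Reactants: 24 penta-MOM ether of the target chalcone
Product: 25 CNP0215517.1
Conditions: conc. HCl (cat.), MeOH, rt
Reagents that add atoms: none
Why: Acid-catalysed transacetalisation of the five MOM ethers to methanol (MOM cleavage) should free all phenols under conditions used for 2′-hydroxy-6′-methoxychalcones, whose hydrogen-bonded carbonyl resists flavanone closure in dilute acid at room temperature.

**Compound list**

1 | 5-methoxybenzene-1,3-diol (5-methoxyresorcinol) | COc1cc(O)cc(O)c1 | starting material
2 | 1-methoxy-3,5-bis(methoxymethoxy)benzene | COCOc1cc(OC)cc(OCOC)c1 | intermediate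
3 | methyl 3-(4-hydroxyphenyl)propanoate | COC(=O)CCc1ccc(O)cc1 | starting material
4 | methyl 3-[4-(methoxymethoxy)phenyl]propanoate | COC(=O)CCc1ccc(OCOC)cc1 | intermediate
5 | 3-[4-(methoxymethoxy)phenyl]propanal | O=CCCc1ccc(OCOC)cc1 | intermediate
6 | 2,3-dibromoprop-1-ene | C=C(Br)CBr | starting material
7 | tributyl(2-bromoprop-2-en-1-yl)stannane | C=C(Br)C[Sn](CCCC)(CCCC)CCCC | intermediate
8 | (4R,5R)-2-(2-bromoprop-2-en-1-yl)-4,5-diphenyl-1,3-bis(4-methylbenzenesulfonyl)-1,3,2-diazaborolidine | C=C(Br)CB1N(S(=O)(=O)c2ccc(C)cc2)[C@H](c2ccccc2)[C@@H](c2ccccc2)N1S(=O)(=O)c1ccc(C)cc1 | intermediate (not isolated)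
9 | (3S)-5-bromo-1-[4-(methoxymethoxy)phenyl]hex-5-en-3-ol | C=C(Br)C[C@H](CCc1ccc(OCOC)cc1)O | intermediate
10 | [4-methoxy-2,6-bis(methoxymethoxy)phenyl]lithium | [Li]c1c(OCOC)cc(OC)cc1OCOC | intermediate (not isolated)
11 | chloro[4-methoxy-2,6-bis(methoxymethoxy)phenyl]zinc | Cl[Zn]c1c(OCOC)cc(OC)cc1OCOC | intermediate (not isolated)
12 | (3S)-5-[4-methoxy-2,6-bis(methoxymethoxy)phenyl]-1-[4-(methoxymethoxy)phenyl]hex-5-en-3-ol | C=C(c1c(OCOC)cc(OC)cc1OCOC)C[C@H](CCc1ccc(OCOC)cc1)O | intermediate
13 | methyl (2E)-3-(4-hydroxyphenyl)prop-2-enoate | COC(=O)/C=C/c1ccc(O)cc1 | starting material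
14 | methyl (2E)-3-[4-(methoxymethoxy)phenyl]prop-2-enoate | COC(=O)/C=C/c1ccc(OCOC)cc1 | intermediate
15 | (2E)-3-[4-(methoxymethoxy)phenyl]prop-2-en-1-ol | OC/C=C/c1ccc(OCOC)cc1 | intermediate
16 | tert-butyl (2E)-3-[4-(methoxymethoxy)phenyl]prop-2-en-1-yl carbonate | CC(C)(C)OC(=O)OC/C=C/c1ccc(OCOC)cc1 | intermediate
17 | lithium (3S)-5-[4-methoxy-2,6-bis(methoxymethoxy)phenyl]-1-[4-(methoxymethoxy)phenyl]hex-5-en-3-olate | C=C(c1c(OCOC)cc(OC)cc1OCOC)C[C@H](CCc1ccc(OCOC)cc1)O[Li] | intermediate (not isolated)
18 | copper alkoxide of 12 (monovalent copper) | C=C(c1c(OCOC)cc(OC)cc1OCOC)C[C@H](CCc1ccc(OCOC)cc1)O[Cu] | intermediate (not isolated)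
19 | 2-[(4S)-4-{[(1S)-1-[4-(methoxymethoxy)phenyl]prop-2-en-1-yl]oxy}-6-[4-(methoxymethoxy)phenyl]hex-1-en-2-yl]-5-methoxy-1,3-bis(methoxymethoxy)benzene | C=C(c1c(OCOC)cc(OC)cc1OCOC)C[C@H](CCc1ccc(OCOC)cc1)O[C@H](c1ccc(OCOC)cc1)C=C | intermediate (key-step precursor)
20 | (2S,6S)-4-[4-methoxy-2,6-bis(methoxymethoxy)phenyl]-6-[4-(methoxymethoxy)phenyl]-2-{2-[4-(methoxymethoxy)phenyl]ethyl}-3,6-dihydro-2H-pyran | O1[C@H](c2ccc(OCOC)cc2)C=C(c2c(OCOC)cc(OC)cc2OCOC)C[C@@H]1CCc1ccc(OCOC)cc1 | intermediate (key-step product)
21 | (2S,4R,6S)-4-[4-methoxy-2,6-bis(methoxymethoxy)phenyl]-2-[4-(methoxymethoxy)phenyl]-6-{2-[4-(methoxymethoxy)phenyl]ethyl}oxane | COCOc1cc(OC)cc(OCOC)c1[C@@H]1C[C@H](CCc2ccc(OCOC)cc2)O[C@H](c2ccc(OCOC)cc2)C1 | intermediate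
22 | (2E)-N-methoxy-3-[4-(methoxymethoxy)phenyl]-N-methylprop-2-enamide | CON(C)C(=O)/C=C/c1ccc(OCOC)cc1 | intermediate
23 | {6-methoxy-2,4-bis(methoxymethoxy)-3-[(2S,4R,6S)-2-[4-(methoxymethoxy)phenyl]-6-{2-[4-(methoxymethoxy)phenyl]ethyl}oxan-4-yl]phenyl}lithium | COCOc1c([Li])c(OC)cc(OCOC)c1[C@@H]1C[C@H](CCc2ccc(OCOC)cc2)O[C@H](c2ccc(OCOC)cc2)C1 | intermediate (not isolated)
24 | (2E)-1-{6-methoxy-2,4-bis(methoxymethoxy)-3-[(2S,4R,6S)-2-[4-(methoxymethoxy)phenyl]-6-{2-[4-(methoxymethoxy)phenyl]ethyl}oxan-4-yl]phenyl}-3-[4-(methoxymethoxy)phenyl]prop-2-en-1-one | COCOc1c(C(=O)/C=C/c2ccc(OCOC)cc2)c(OC)cc(OCOC)c1[C@@H]1C[C@H](CCc2ccc(OCOC)cc2)O[C@H](c2ccc(OCOC)cc2)C1 | intermediate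
25 | CNP0215517.1, (2E)-1-{2,4-dihydroxy-3-[(2S,4R,6S)-2-(4-hydroxyphenyl)-6-[2-(4-hydroxyphenyl)ethyl]oxan-4-yl]-6-methoxyphenyl}-3-(4-hydroxyphenyl)prop-2-en-1-one | COc1cc(O)c([C@@H]2C[C@H](CCc3ccc(O)cc3)O[C@H](c3ccc(O)cc3)C2)c(O)c1C(=O)/C=C/c1ccc(O)cc1 | target

**Step count and risks**

Total step count: 15. Longest linear sequence: 9 steps (3 → 4 → 5 → 9 → 12 → 19 → 20 → 21 → 24 → 25).

The three steps most likely to fail:

Step 11. The hindered 1,1-disubstituted alkene may engage the ruthenium alkylidene too slowly, so that intermolecular metathesis through the vinyl group, catalyst decay or ruthenium hydride migration of the allylic ether takes over. The fallback closes the same ring by a Prins cyclisation and sets out from alcohol 12. Condensation of 12 with commercial 4-(methoxymethoxy)benzaldehyde (O=Cc1ccc(OCOC)cc1) under In(OTf)3 catalysis in CH2Cl2 over molecular sieves would give an oxocarbenium ion that is captured by the 1,1-disubstituted alkene through a chair with both substituents equatorial, so that C6 is set cis to C2 by the substrate. Loss of a proton from the tertiary cation at C4 would give dihydropyran 20 together with its double-bond isomer, (2S,6S)-4-[4-methoxy-2,6-bis(methoxymethoxy)phenyl]-2-[4-(methoxymethoxy)phenyl]-6-{2-[4-(methoxymethoxy)phenyl]ethyl}-3,6-dihydro-2H-pyran F1. The route is rejoined at 20; F1 would be taken through step 12 alongside it, since both olefin isomers are reduced to 21.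

Step 12. Hydrogen may add with poor facial selectivity at C4, the palladium surface may move the double bond towards C6 and erode that centre, or the allylic benzylic C6–O bond may be hydrogenolysed. The fallback replaces surface syn-addition under kinetic control by stepwise hydrogen-atom transfer under thermodynamic control. Starting from 20, Mn(dpm)3 (cat.), PhSiH3 and t-BuOOH in i-PrOH at rt would deliver a hydrogen atom to C5, and the tertiary C4 radical would be quenched from the axial direction to place ring A equatorial. No metal surface is present, so migration and hydrogenolysis are avoided. The sequence passes through no new isolable compound (F0) and returns to the route at 21.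

Step 14. Metalation may compete ortho to the single MOM ethers of the two 4-(methoxymethoxy)phenyl rings or at the benzylic C6–H, leading to acylation at the wrong ring or to ring opening. The fallback fixes the site by electrophilic substitution and sets out from 21. N-bromosuccinimide (1.0 equiv) in MeCN at −40 °C should brominate only the trioxygenated ring A at its single free position, giving (2S,4R,6S)-4-[3-bromo-4-methoxy-2,6-bis(methoxymethoxy)phenyl]-2-[4-(methoxymethoxy)phenyl]-6-{2-[4-(methoxymethoxy)phenyl]ethyl}oxane F2. Bromine–lithium exchange with n-BuLi in THF at −78 °C would then generate aryllithium 23 without any competing deprotonation, and addition of Weinreb amide 22 returns the route at 24.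

**Further compounds**

F1 | step 11 | (2S,6S)-4-[4-methoxy-2,6-bis(methoxymethoxy)phenyl]-2-[4-(methoxymethoxy)phenyl]-6-{2-[4-(methoxymethoxy)phenyl]ethyl}-3,6-dihydro-2H-pyran | O1[C@H](c2ccc(OCOC)cc2)CC(c2c(OCOC)cc(OC)cc2OCOC)=C[C@@H]1CCc1ccc(OCOC)cc1
F0 | step 12 | none | none
F2 | step 14 | (2S,4R,6S)-4-[3-bromo-4-methoxy-2,6-bis(methoxymethoxy)phenyl]-2-[4-(methoxymethoxy)phenyl]-6-{2-[4-(methoxymethoxy)phenyl]ethyl}oxane | COCOc1c(Br)c(OC)cc(OCOC)c1[C@@H]1C[C@H](CCc2ccc(OCOC)cc2)O[C@H](c2ccc(OCOC)cc2)C1
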